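The route cuts the two bonds between the inner CH2 carbons (on C6 and C8 of ring A) and C1'' of the inner rings, making ring A the electrophile. It exploits that each inner ring is a phenol whose C2''–OH lies ortho to C1'' and para to C5'', hence an isomer of a 4-substituted 6-arylidenecyclohex-2-enone, and that both CH2 groups flank the 7-OMe carbon symmetrically. In one flask, two enone enolates condense with a ring A 1,3-dialdehyde and base shifts the exocyclic alkenes into the rings, giving both C–C bonds and both inner arenes. The dialdehyde carries MOM ethers and a bromine at the future C4a; C2 is set later by asymmetric phenyl addition to a chromone.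

Key step: step 9

Assumption: the (S)-configured diphosphine of step 13 is taken to deliver phenyl to the same enone face as (S)-BINAP does with cyclohex-2-enone, which corresponds to (2S) here. If the sense proves opposite, the (R)-ligand is used.

Step 1
Reactants: 1 5-methoxyresorcinol
Product: 2 1-methoxy-3,5-bis(methoxymethoxy)benzene
Conditions: NaH (2.3 equiv), MOMCl (2.3 equiv), DMF, 0 °C → rt
Reagents that add atoms: chloromethyl methyl ether, COCCl
Why: Twofold O-alkylation of the sodium phenoxides with the reactive α-chloro ether (Williamson-type ether synthesis) installs the two acetal ethers that later direct the ring metalations.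

Step 2
Reactants: 2 1-methoxy-3,5-bis(methoxymethoxy)benzene
Product: 4 [4-methoxy-2,6-bis(methoxymethoxy)phenyl]trimethylsilane, via aryllithium 3 (not isolated)
Conditions: n-BuLi (1.1 equiv), THF, 0 °C; Me3SiCl, −78 °C → rt
Reagents that add atoms: chlorotrimethylsilane, C[Si](C)(C)Cl
Why: Directed ortho-metalation, in which the two MOM ethers cooperate so that n-BuLi removes the hydrogen between them, and silylation blocks this most acidic site (the future C4a) during the next two metalations.

Step 3
Reactants: 4 [4-methoxy-2,6-bis(methoxymethoxy)phenyl]trimethylsilane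
Product: 6 6-methoxy-2,4-bis(methoxymethoxy)-3-(trimethylsilyl)benzaldehyde, via aryllithium 5 (not isolated)
Conditions: n-BuLi (1.2 equiv), TMEDA, THF, 0 °C; DMF, −78 °C → rt; H2O
Reagents that add atoms: N,N-dimethylformamide, CN(C)C=O
Why: Directed ortho-metalation and formylation with DMF, where the two remaining ring hydrogens are equivalent and each lies between OMe and OMOM, so only one aldehyde can form.

Step 4
Reactants: 6 6-methoxy-2,4-bis(methoxymethoxy)-3-(trimethylsilyl)benzaldehyde
Product: 9 2-methoxy-4,6-bis(methoxymethoxy)-5-(trimethylsilyl)benzene-1,3-dicarbaldehyde, via lithium amino alkoxide 7 (not isolated), via ring-lithiated amino alkoxide 8 (not isolated)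
Conditions: Me2NCH2CH2NHMe, n-BuLi, THF, −20 °C, then 6; n-BuLi (2 equiv), −20 → 0 °C; DMF, −78 °C → rt; H2O
Reagents that add atoms: N,N-dimethylformamide, CN(C)C=O
Why: A free formyl group would not survive n-BuLi, so it is masked in the flask as its lithium α-amino alkoxide, after which directed ortho-metalation can only remove the single remaining ring hydrogen (between OMe and OMOM), DMF delivers the second formyl group and the mask falls off on aqueous work-up.

Step 5
Reactants: 9 2-methoxy-4,6-bis(methoxymethoxy)-5-(trimethylsilyl)benzene-1,3-dicarbaldehyde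
Product: 10 5-bromo-2-methoxy-4,6-bis(methoxymethoxy)benzene-1,3-dicarbaldehyde
Conditions: NBS (1.05 equiv), MeCN, dark, 0 °C → rt; H2O
Reagents that add atoms: N-bromosuccinimide, O=C1CCC(=O)N1Br
Why: Ipso-bromodesilylation (electrophilic aromatic substitution at the C–Si carbon) is favoured because this carbon is ortho or para to all three oxygen donors, meta to both formyl groups and activated by the β-silicon effect; the silyl group leaves on the succinimide nitrogen without release of acid, so the MOM ethers stay, and the bromine turns the later C4a metalation into a halogen–lithium exchange.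

Step 6
Reactants: 11 [2-(benzyloxy)phenyl]methanol
Product: 12 1-(benzyloxy)-2-(bromomethyl)benzene
Conditions: PBr3 (0.4 equiv), Et2O, 0 °C
Reagents that add atoms: phosphorus tribromide, BrP(Br)Br
Why: SN2 displacement by bromide of the primary benzylic alcohol activated as its phosphite ester, with the aryl benzyl ether inert.

Step 7
Reactants: 13 3-ethoxycyclohex-2-en-1-one; 12 1-(benzyloxy)-2-(bromomethyl)benzene
Product: 15 6-[2-(benzyloxy)benzyl]-3-ethoxycyclohex-2-en-1-one (racemic), via lithium dienolate 14 (not isolated)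
Conditions: LiN(i-Pr)2 (LDA), THF, −78 °C; 12, −78 °C → rt
Reagents that add atoms: none
Why: First half of the Stork–Danheiser sequence, in which kinetic deprotonation of the vinylogous ester can occur only at C6 and the dienolate is alkylated by the reactive benzylic bromide in an SN2 reaction, giving a racemic centre that is erased in step 9.

Step 8
Reactants: 15 6-[2-(benzyloxy)benzyl]-3-ethoxycyclohex-2-en-1-one
Product: 17 4-[2-(benzyloxy)benzyl]cyclohex-2-en-1-one (racemic), via allylic alcohol 16 (not isolated)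
Conditions: LiAlH4, Et2O, 0 °C; 1 M aq HCl, THF, 0 °C → rt
Reagents that add atoms: water, O
Why: Second half of the Stork–Danheiser sequence, in which 1,2-reduction of the vinylogous ester and mild acid hydrolysis of the enol ether with loss of the allylic hydroxyl transpose the carbonyl group, so the benzyl substituent ends at C4 of a cyclohex-2-enone, and the benzyl ether tolerates both hydride and dilute acid.

Step 9
Reactants: 17 4-[2-(benzyloxy)benzyl]cyclohex-2-en-1-one (2.4 equiv); 10 5-bromo-2-methoxy-4,6-bis(methoxymethoxy)benzene-1,3-dicarbaldehyde (1 equiv)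
Product: 21 2,2'-{[5-bromo-2-methoxy-4,6-bis(methoxymethoxy)-1,3-phenylene]bis(methylene)}bis{4-[2-(benzyloxy)benzyl]phenol}, via lithium dienolate 18 (not isolated), via bis(aldol acetate) 19 (not isolated), via bis(arylidene)dienone 20 (not isolated)
Conditions: LiN(i-Pr)2 (2.3 equiv), THF, −78 °C; 10, −78 °C; Ac2O (4 equiv), −78 → 0 °C; KOt-Bu (10 equiv), t-BuOH–THF, 0 → 40 °C; AcOH quench
Reagents that add atoms: none
Why: LDA removes a hydrogen from the only α′-position (C6) of 17 under kinetic control, the cross-conjugated dienolate 18 adds to both formyl groups of 10, and acetylation of the adduct in the flask turns each carbinol oxygen into a leaving group so that E1cB loss of acetate outruns retro-aldol cleavage. KOt-Bu then relays protons in dienone 20 (γ-deprotonation at C4, α-reprotonation, removal of the now doubly allylic C5–H, protonation at the exocyclic carbon) to the keto tautomer of the phenol, whose enolisation and deprotonation to the phenoxide make the sequence irreversible. The closest known chemistry is the aldol condensation of cyclohex-2-enones with aromatic aldehydes followed by base-induced isoaromatisation of the 6-arylidene enones to 2-benzylphenols, here run twice on one arene. No ring is closed and no stereocentre survives: the racemic C4 centres, the carbinol centres and the alkene geometry are all erased on aromatisation, so the diastereomer mixture converges on one product. Site selectivity is secured twice over, since 17 has a single α′-CH2 and since a stray attack through C2 would give the same arene, C2 and C6 being equivalent once the C4 substituent lies para to the hydroxyl. Ring A reacts as the electrophile and has no free ring position (Br sits at the future C4a), so over-benzylation, ortho/para mixtures and oligomers cannot arise, and MOM ethers, benzyl ethers and the aryl bromide (no ortho hydrogen, hence no aryne) are inert to the bases used.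

Step 10
Reactants: 21 2,2'-{[5-bromo-2-methoxy-4,6-bis(methoxymethoxy)-1,3-phenylene]bis(methylene)}bis{4-[2-(benzyloxy)benzyl]phenol}
Product: 22 1-bromo-4-methoxy-2,6-bis(methoxymethoxy)-3,5-bis{2-(benzyloxy)-5-[2-(benzyloxy)benzyl]benzyl}benzene
Conditions: BnBr (2.5 equiv), K2CO3, DMF, 40 °C
Reagents that add atoms: benzyl bromide, BrCc1ccccc1
Why: Williamson ether synthesis on the two new phenols removes the acidic protons before the organolithium step and gives all four arm oxygens the same acid-stable, hydrogenolysable group.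

Step 11
Reactants: 22 1-bromo-4-methoxy-2,6-bis(methoxymethoxy)-3,5-bis{2-(benzyloxy)-5-[2-(benzyloxy)benzyl]benzyl}benzene
Product: 24 1-[4-methoxy-2,6-bis(methoxymethoxy)-3,5-bis{2-(benzyloxy)-5-[2-(benzyloxy)benzyl]benzyl}phenyl]ethan-1-one, via aryllithium 23 (not isolated)
Conditions: n-BuLi (1.05 equiv), THF, −78 °C; MeC(O)N(OMe)Me, −78 → 0 °C; H2O
Reagents that add atoms: N-methoxy-N-methylacetamide, CC(=O)N(C)OC
Why: Bromine–lithium exchange at −78 °C is much faster than deprotonation of the diarylmethane CH2 groups or the benzyl ethers and places lithium only at the future C4a, and the chelated tetrahedral adduct of the Weinreb ketone synthesis stops the acylation at the ketone.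

Step 12
Reactants: 24 1-[4-methoxy-2,6-bis(methoxymethoxy)-3,5-bis{2-(benzyloxy)-5-[2-(benzyloxy)benzyl]benzyl}phenyl]ethan-1-one
Product: 26 6,8-bis{2-(benzyloxy)-5-[2-(benzyloxy)benzyl]benzyl}-5-hydroxy-7-methoxy-4H-chromen-4-one, via enaminone 25 (not isolated)
Conditions: Me2NCH(OMe)2, toluene, 110 °C; evaporate; HCl (3 equiv), MeOH–THF, 50 °C; aq NaHCO3
Reagents that add atoms: N,N-dimethylformamide dimethyl acetal, COC(OC)N(C)C
Why: Standard enaminone route to chromones, in which the methyl ketone condenses with the amide acetal, HCl removes the two MOM groups next to the carbonyl, and one of the two symmetry-equivalent phenols adds to the β-carbon and expels dimethylamine (6-endo-trig addition–elimination), while the benzyl ethers resist the acid.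

Step 13
Reactants: 26 6,8-bis{2-(benzyloxy)-5-[2-(benzyloxy)benzyl]benzyl}-5-hydroxy-7-methoxy-4H-chromen-4-one; 27 phenylboronic acid (3 equiv)
Product: 28 (2S)-6,8-bis{2-(benzyloxy)-5-[2-(benzyloxy)benzyl]benzyl}-5-hydroxy-7-methoxy-2-phenylchroman-4-one
Conditions: [Rh(OH)(cod)]2 (2.5 mol %), (S)-MeO-F12-BIPHEP (5.5 mol %), toluene–H2O, 25–40 °C
Reagents that add atoms: none
Why: Rhodium-catalysed asymmetric 1,4-addition of an arylboronic acid to a chromone (Hayashi–Miyaura reaction), known for 5,7-dioxygenated chromones, in which the phenyl–rhodium species held in the chiral pocket of the (S)-diphosphine inserts into C2=C3 from one face and hydrolysis of the rhodium enolate releases the (2S)-flavanone, while the neutral, base-free medium avoids retro-oxa-Michael racemisation of the new C2 centre.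

Step 14
Reactants: 28 (2S)-6,8-bis{2-(benzyloxy)-5-[2-(benzyloxy)benzyl]benzyl}-5-hydroxy-7-methoxy-2-phenylchroman-4-one
Product: 29 (2S)-5-hydroxy-6,8-bis[2-hydroxy-5-(2-hydroxybenzyl)benzyl]-7-methoxy-2-phenylchroman-4-one, 5''-(2''''-hydroxybenzyl)uvarinol
Conditions: H2 (1 atm), 10% Pd/C, EtOAc–MeOH, rt
Reagents that add atoms: none
Why: Heterogeneous hydrogenolysis of the four aryl benzyl ethers under neutral conditions is much faster than cleavage of the cyclic C2–O1 bond, leaves the hydrogen-bonded, electron-rich C4 ketone and the diarylmethane links alone, and gives the base-sensitive C2 centre no chance to epimerise.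

Compound list
1 | 5-methoxyresorcinol | COc1cc(O)cc(O)c1 | starting material
2 | 1-methoxy-3,5-bis(methoxymethoxy)benzene | COCOc1cc(OC)cc(OCOC)c1 | intermediate
3 | [4-methoxy-2,6-bis(methoxymethoxy)phenyl]lithium | [Li]c1c(OCOC)cc(OC)cc1OCOC | intermediate
4 | [4-methoxy-2,6-bis(methoxymethoxy)phenyl]trimethylsilane | COCOc1cc(OC)cc(OCOC)c1[Si](C)(C)C | intermediate
5 | [6-methoxy-2,4-bis(methoxymethoxy)-3-(trimethylsilyl)phenyl]lithium | [Li]c1c(OC)cc(OCOC)c([Si](C)(C)C)c1OCOC | intermediate
6 | 6-methoxy-2,4-bis(methoxymethoxy)-3-(trimethylsilyl)benzaldehyde | O=Cc1c(OC)cc(OCOC)c([Si](C)(C)C)c1OCOC | intermediate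
7 | lithium {[2-(dimethylamino)ethyl](methyl)amino}[6-methoxy-2,4-bis(methoxymethoxy)-3-(trimethylsilyl)phenyl]methanolate | [Li]OC(N(C)CCN(C)C)c1c(OC)cc(OCOC)c([Si](C)(C)C)c1OCOC | intermediate
8 | 5-lithio derivative of 7 (lithium on the ring carbon between OMe and OMOM) | [Li]OC(N(C)CCN(C)C)c1c(OC)c([Li])c(OCOC)c([Si](C)(C)C)c1OCOC | intermediate
9 | 2-methoxy-4,6-bis(methoxymethoxy)-5-(trimethylsilyl)benzene-1,3-dicarbaldehyde | COc1c(C=O)c(OCOC)c([Si](C)(C)C)c(OCOC)c1C=O | intermediate
10 | 5-bromo-2-methoxy-4,6-bis(methoxymethoxy)benzene-1,3-dicarbaldehyde | COc1c(C=O)c(OCOC)c(Br)c(OCOC)c1C=O | intermediate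
11 | [2-(benzyloxy)phenyl]methanol | OCc1ccccc1OCc1ccccc1 | starting material
12 | 1-(benzyloxy)-2-(bromomethyl)benzene | BrCc1ccccc1OCc1ccccc1 | intermediate
13 | 3-ethoxycyclohex-2-en-1-one | CCOC1=CC(=O)CCC1 | starting material
14 | lithium 3-ethoxycyclohexa-1,3-dien-1-olate (kinetic dienolate of 13) | CCOC1=CC(O[Li])=CCC1 | intermediate
15 | 6-[2-(benzyloxy)benzyl]-3-ethoxycyclohex-2-en-1-one (racemic) | CCOC1=CC(=O)C(Cc2ccccc2OCc2ccccc2)CC1 | intermediate
16 | 6-[2-(benzyloxy)benzyl]-3-ethoxycyclohex-2-en-1-ol (mixture of diastereomers) | CCOC1=CC(O)C(Cc2ccccc2OCc2ccccc2)CC1 | intermediate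
17 | 4-[2-(benzyloxy)benzyl]cyclohex-2-en-1-one (racemic) | O=C1C=CC(Cc2ccccc2OCc2ccccc2)CC1 | intermediate
18 | lithium 4-[2-(benzyloxy)benzyl]cyclohexa-1,5-dien-1-olate (kinetic dienolate of 17) | [Li]OC1=CCC(Cc2ccccc2OCc2ccccc2)C=C1 | intermediate
19 | [5-bromo-2-methoxy-4,6-bis(methoxymethoxy)-1,3-phenylene]bis({5-[2-(benzyloxy)benzyl]-2-oxocyclohex-3-en-1-yl}methylene) diacetate (mixture of diastereomers) | COc1c(C(OC(C)=O)C2CC(Cc3ccccc3OCc3ccccc3)C=CC2=O)c(OCOC)c(Br)c(OCOC)c1C(OC(C)=O)C1CC(Cc2ccccc2OCc2ccccc2)C=CC1=O | intermediate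
20 | 6,6'-{[5-bromo-2-methoxy-4,6-bis(methoxymethoxy)-1,3-phenylene]dimethylylidene}bis{4-[2-(benzyloxy)benzyl]cyclohex-2-en-1-one} (isomer mixture, geometry of no consequence) | COc1c(C=C2CC(Cc3ccccc3OCc3ccccc3)C=CC2=O)c(OCOC)c(Br)c(OCOC)c1C=C1CC(Cc2ccccc2OCc2ccccc2)C=CC1=O | intermediate
21 | 2,2'-{[5-bromo-2-methoxy-4,6-bis(methoxymethoxy)-1,3-phenylene]bis(methylene)}bis{4-[2-(benzyloxy)benzyl]phenol} | COc1c(Cc2cc(Cc3ccccc3OCc3ccccc3)ccc2O)c(OCOC)c(Br)c(OCOC)c1Cc1cc(Cc2ccccc2OCc2ccccc2)ccc1O | intermediate
22 | 1-bromo-4-methoxy-2,6-bis(methoxymethoxy)-3,5-bis{2-(benzyloxy)-5-[2-(benzyloxy)benzyl]benzyl}benzene | COc1c(Cc2cc(Cc3ccccc3OCc3ccccc3)ccc2OCc2ccccc2)c(OCOC)c(Br)c(OCOC)c1Cc1cc(Cc2ccccc2OCc2ccccc2)ccc1OCc1ccccc1 | intermediate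
23 | aryllithium from 22 (Li in place of Br) | COc1c(Cc2cc(Cc3ccccc3OCc3ccccc3)ccc2OCc2ccccc2)c(OCOC)c([Li])c(OCOC)c1Cc1cc(Cc2ccccc2OCc2ccccc2)ccc1OCc1ccccc1 | intermediate
24 | 1-[4-methoxy-2,6-bis(methoxymethoxy)-3,5-bis{2-(benzyloxy)-5-[2-(benzyloxy)benzyl]benzyl}phenyl]ethan-1-one | COc1c(Cc2cc(Cc3ccccc3OCc3ccccc3)ccc2OCc2ccccc2)c(OCOC)c(C(C)=O)c(OCOC)c1Cc1cc(Cc2ccccc2OCc2ccccc2)ccc1OCc1ccccc1 | intermediate
25 | (E)-3-(dimethylamino)-1-[4-methoxy-2,6-bis(methoxymethoxy)-3,5-bis{2-(benzyloxy)-5-[2-(benzyloxy)benzyl]benzyl}phenyl]prop-2-en-1-one | COc1c(Cc2cc(Cc3ccccc3OCc3ccccc3)ccc2OCc2ccccc2)c(OCOC)c(C(=O)/C=C/N(C)C)c(OCOC)c1Cc1cc(Cc2ccccc2OCc2ccccc2)ccc1OCc1ccccc1 | intermediate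
26 | 6,8-bis{2-(benzyloxy)-5-[2-(benzyloxy)benzyl]benzyl}-5-hydroxy-7-methoxy-4H-chromen-4-one | COc1c(Cc2cc(Cc3ccccc3OCc3ccccc3)ccc2OCc2ccccc2)c(O)c2c(c1Cc1cc(Cc3ccccc3OCc3ccccc3)ccc1OCc1ccccc1)OC=CC2=O | intermediate
27 | phenylboronic acid | OB(O)c1ccccc1 | starting material
28 | (2S)-6,8-bis{2-(benzyloxy)-5-[2-(benzyloxy)benzyl]benzyl}-5-hydroxy-7-methoxy-2-phenylchroman-4-one | COc1c(Cc2cc(Cc3ccccc3OCc3ccccc3)ccc2OCc2ccccc2)c(O)c2c(c1Cc1cc(Cc3ccccc3OCc3ccccc3)ccc1OCc1ccccc1)O[C@H](c1ccccc1)CC2=O | intermediate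
29 | (2S)-5-hydroxy-6,8-bis[2-hydroxy-5-(2-hydroxybenzyl)benzyl]-7-methoxy-2-phenylchroman-4-one, 5''-(2''''-hydroxybenzyl)uvarinol | COc1c(Cc2cc(Cc3ccccc3O)ccc2O)c(O)c2c(c1Cc1cc(Cc3ccccc3O)ccc1O)O[C@H](c1ccccc1)CC2=O | target

Total step count: 14. Longest linear sequence: 11 steps (steps 1–5, then 9–14). The enone branch (steps 6–8) joins at step 9.

Steps most likely to fail

Step 9. The crowded adducts may cleave by retro-aldol reaction. The sequence may stall after the first condensation, or the enone may self-condense under base before aromatisation. The fallback replaces the enolate by an aryl-metal nucleophile and corrects the oxidation level afterwards. It sets out from 12 and 10 and comes back at 22.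
- Suzuki–Miyaura coupling of the benzylic bromide 12 with 4-hydroxyphenylboronic acid (Pd(PPh3)4, K2CO3, dioxane–H2O, 80 °C) should give 4-[2-(benzyloxy)benzyl]phenol F1.
- Bromination of the more activated free-phenol ring, whose para position is blocked (NBS, CH2Cl2, −20 °C), should give 4-[2-(benzyloxy)benzyl]-2-bromophenol F2.
- Benzylation (BnBr, K2CO3, DMF) gives 1-(benzyloxy)-4-[2-(benzyloxy)benzyl]-2-bromobenzene F3.
- Bromine–lithium exchange (n-BuLi, THF, −78 °C) gives {2-(benzyloxy)-5-[2-(benzyloxy)benzyl]phenyl}lithium F4. Two equivalents of it add at −78 °C to both formyl groups of 10, faster than any exchange with the ring A bromide, to give the bis(diarylmethanol) F5.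
- Ionic reduction (Et3SiH, a few equivalents of TFA, CH2Cl2, −40 °C) then delivers 22. The cation is strongly stabilised by the trioxygenated ring A, so it should form before the MOM ethers are attacked. Steps 9 and 10 are bypassed.

Step 13. Insertion of the phenyl–rhodium species into the electron-rich, 8-substituted chromone may be slow, so that protodeboronation wins, or facial selectivity may be poor. The fallback takes the stereocentre from the chiral pool and closes ring C by substitution. It sets out from 22 and comes back at 28.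
- Commercial ethyl (R)-3-hydroxy-3-phenylpropanoate is converted (MeNHOMe·HCl, i-PrMgCl, THF, −20 °C) into (R)-3-hydroxy-N-methoxy-N-methyl-3-phenylpropanamide F6.
- Silylation (TBSCl, imidazole, DMF) gives (R)-3-[(tert-butyldimethylsilyl)oxy]-N-methoxy-N-methyl-3-phenylpropanamide F7.
- Compound 22 is lithiated as in step 11 (via 23) and acylated with F7 to give the (R)-β-silyloxy aryl ketone F8.
- Dilute HCl in MeOH–THF at room temperature removes the two MOM groups next to the carbonyl and the silyl group to give the (R)-β-hydroxy-2',6'-dihydroxyaryl ketone F9.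
- An intramolecular Mitsunobu reaction (PPh3, DIAD, THF, 0 °C) closes ring C by 6-exo-tet SN2 displacement with inversion, (R) to (S), giving 28. Steps 11–13 are bypassed.

Step 11. Proton transfer from the acetamide to the crowded aryllithium (enolisation instead of addition) would merely debrominate ring A. The fallback replaces acyl substitution by carbonyl addition and oxidation. It sets out from 22 and comes back at 24. Aryllithium 23, made as before, is trapped at −78 °C with acetaldehyde, a small and far more electrophilic partner. This gives the racemic 1-arylethanol F10, which Dess–Martin periodinane (CH2Cl2, NaHCO3, rt) oxidises to 24.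

Further compounds
F1 | step 9 | 4-[2-(benzyloxy)benzyl]phenol | Oc1ccc(Cc2ccccc2OCc2ccccc2)cc1
F2 | step 9 | 4-[2-(benzyloxy)benzyl]-2-bromophenol | Oc1ccc(Cc2ccccc2OCc2ccccc2)cc1Br
F3 | step 9 | 1-(benzyloxy)-4-[2-(benzyloxy)benzyl]-2-bromobenzene | Brc1cc(Cc2ccccc2OCc2ccccc2)ccc1OCc1ccccc1
F4 | step 9 | {2-(benzyloxy)-5-[2-(benzyloxy)benzyl]phenyl}lithium | [Li]c1cc(Cc2ccccc2OCc2ccccc2)ccc1OCc1ccccc1
F5 | step 9 | [5-bromo-2-methoxy-4,6-bis(methoxymethoxy)-1,3-phenylene]bis({2-(benzyloxy)-5-[2-(benzyloxy)benzyl]phenyl}methanol) (mixture of diastereomers) | COc1c(C(O)c2cc(Cc3ccccc3OCc3ccccc3)ccc2OCc2ccccc2)c(OCOC)c(Br)c(OCOC)c1C(O)c1cc(Cc2ccccc2OCc2ccccc2)ccc1OCc1ccccc1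
F6 | step 13 | (R)-3-hydroxy-N-methoxy-N-methyl-3-phenylpropanamide | CON(C)C(=O)C[C@@H](O)c1ccccc1
F7 | step 13 | (R)-3-[(tert-butyldimethylsilyl)oxy]-N-methoxy-N-methyl-3-phenylpropanamide | CON(C)C(=O)C[C@@H](O[Si](C)(C)C(C)(C)C)c1ccccc1
F8 | step 13 | (R)-3-[(tert-butyldimethylsilyl)oxy]-1-[4-methoxy-2,6-bis(methoxymethoxy)-3,5-bis{2-(benzyloxy)-5-[2-(benzyloxy)benzyl]benzyl}phenyl]-3-phenylpropan-1-one | COc1c(Cc2cc(Cc3ccccc3OCc3ccccc3)ccc2OCc2ccccc2)c(OCOC)c(C(=O)C[C@@H](O[Si](C)(C)C(C)(C)C)c2ccccc2)c(OCOC)c1Cc1cc(Cc2ccccc2OCc2ccccc2)ccc1OCc1ccccc1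
F9 | step 13 | (R)-1-[2,6-dihydroxy-4-methoxy-3,5-bis{2-(benzyloxy)-5-[2-(benzyloxy)benzyl]benzyl}phenyl]-3-hydroxy-3-phenylpropan-1-one | COc1c(Cc2cc(Cc3ccccc3OCc3ccccc3)ccc2OCc2ccccc2)c(O)c(C(=O)C[C@@H](O)c2ccccc2)c(O)c1Cc1cc(Cc2ccccc2OCc2ccccc2)ccc1OCc1ccccc1
F10 | step 11 | 1-[4-methoxy-2,6-bis(methoxymethoxy)-3,5-bis{2-(benzyloxy)-5-[2-(benzyloxy)benzyl]benzyl}phenyl]ethan-1-ol (racemic) | COc1c(Cc2cc(Cc3ccccc3OCc3ccccc3)ccc2OCc2ccccc2)c(OCOC)c(C(C)O)c(OCOC)c1Cc1cc(Cc2ccccc2OCc2ccccc2)ccc1OCc1ccccc1
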